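A direct plan would acetylate 3,5-dimethoxy-4-methylphenol (A1) to the o-hydroxyacetophenone A2, join A2 to methyl triacontanoate (A3) by a crossed Claisen condensation to the 1,3-diketone A4, close the pyranone with acid to the dimethoxychromone A5, and finish with BBr3.
Its weakest steps would be:
- The crossed Claisen condensation of A2 with A3: an intermolecular C–C bond formation between a hindered phenoxide-enolate and a waxy, sparingly soluble C30 ester under excess NaH, on which all convergence would rest.
- The final double O-demethylation of A5: the methyl ethers would be carried only to force ring closure through one phenol, and their removal would expose the finished, poorly soluble chromone to excess BBr3 (slow 7-OMe cleavage, risk of pyranone opening and 6-methyl/8-methyl scrambling).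
- The run-up to A1 and A3: an arene C–H oxidation for the phenol and oxidation-state and ester changes for the chain, none of which would build the skeleton.

**Retrosynthetic overview**
Ring A (C4a–C5–C6–C7–C8–C8a) carries oxygen at C5 and C7 on either side of C6–CH3, so it is the enol form of a 2-methyl-1,3-diketone. It is cut at C5–C6 and C7–C8 and made last, by a Claisen ring closure on a pre-formed γ-pyrone.
Ring order: the pyranone first (C4–C4a and O1–C8a from an acylketene of triacontanoic acid and a β-enamino ester), then the benzene ring (C7–C8 by lateral acylation, C5–C6 by Claisen cyclisation).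
O1 is bonded to C8a before any phenol exists, so the 6-methyl/8-methyl question cannot arise. No oxygen is ever protected, so there is no demethylation. The C30 acid enters in the first step under mild coupling conditions, not in a late crossed Claisen.

Key step: step 4

Remark: the target has no stereocentre, and the four starting materials of the route are taken as articles of commerce.

Step 1
Reactants: 1 triacontanoic acid; 2 Meldrum's acid (2,2-dimethyl-1,3-dioxane-4,6-dione)
Product: 3 5-(1-hydroxytriacontylidene)-2,2-dimethyl-1,3-dioxane-4,6-dione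
Conditions: DCC (1.1 equiv), DMAP (1.5 equiv), CH2Cl2–THF, 0 → 30 °C; cold aq. KHSO4 wash
Reagents that add atoms: none
Why: Carbodiimide-mediated C-acylation of Meldrum's acid (Oikawa–Yonemitsu acylation) should turn the C30 acid, whose carboxyl carbon is the future C2, into a stable enolised acyl Meldrum's acid that serves as a latent acylketene, and no stereocentre is formed.

Step 2
Reactants: 3 5-(1-hydroxytriacontylidene)-2,2-dimethyl-1,3-dioxane-4,6-dione; 4 ethyl (E)-3-(pyrrolidin-1-yl)but-2-enoate
Product: 7 ethyl 2-methyl-6-nonacosyl-4-oxo-4H-pyran-3-carboxylate, via triacontanoylketene 5 (not isolated), via C-acylated enamino ester 6 (not isolated)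
Conditions: slow addition of 3 to 4 (1.5 equiv), toluene, 100 °C; then AcOH, 80 °C
Reagents that add atoms: none
Why: Thermal retro-hetero-Diels–Alder loss of acetone and CO2 should give the acylketene, which C-acylates the nucleophilic α-carbon of the enamino ester, and acid should then close the γ-pyrone by attack of the enol oxygen on the iminium carbon with loss of pyrrolidine (the acylketene–enamine condensation by which diketene or dioxinones and enamines give 4-pyranones), with no stereocentre formed.

Step 3
Reactants: 7 ethyl 2-methyl-6-nonacosyl-4-oxo-4H-pyran-3-carboxylate; 8 N-methoxy-N-methylpropanamide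
Product: 11 ethyl 6-nonacosyl-4-oxo-2-(2-oxobutyl)-4H-pyran-3-carboxylate, via lithium dienolate 9 (not isolated), via lithium hemiaminal adduct 10 (not isolated)
Conditions: LiN(SiMe3)2 (1.1 equiv), THF, −20 → 0 °C; 8 (1.5 equiv), 0 °C → rt; aq. NH4Cl
Reagents that add atoms: none
Why: Lateral (vinylogous) deprotonation should occur at the 2-methyl group, whose dienolate is conjugated with both the C4 ketone and the C3 ester and is therefore far more acidic than the CH2 of the chain, and a Weinreb ketone synthesis of the toluate-anion type should then form C7–C8 through a chelated adduct that cannot over-acylate, the carbinol carbon of 10 being racemic and lost on collapse.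

Step 4
Reactants: 11 ethyl 6-nonacosyl-4-oxo-2-(2-oxobutyl)-4H-pyran-3-carboxylate
Product: 14 5,7-dihydroxy-6-methyl-2-nonacosyl-4H-chromen-4-one, via dilithium dianion 12 (not isolated), via chromene-4,5,7-trione 13 (not isolated)
Conditions: LiN(i-Pr)2 (3.5 equiv), THF, −40 °C → rt; then 1 M HCl
Reagents that add atoms: none
Why: The first equivalent of base should remove the C8 proton between the ketone and the pyranone and a second a C6 proton of the ethyl ketone, giving the Harris-type dianion 12, whose last-formed and most nucleophilic C6 carbanion adds to the neighbouring ester carbonyl; loss of ethoxide gives trione 13, which enolises to the aromatic 5,7-diol. The closest known reaction is the base-induced Claisen (Dieckmann-type) cyclisation of 2-(2-oxoalkyl)benzoates to naphthalene-1,3-diols, the laboratory counterpart of polyketide Claisen aromatisation. Ring A is closed in the 6-exo-trig mode by formation of C5–C6, the pyranone ring being already in place. No stereocentre remains, since C6 of 13 is transient, racemic and erased on aromatisation. The step needs C-acylation and not O-acylation, and C6 and not C8 as the nucleophile: attack from C8 would need a four-membered ring, the dianion reacts at carbon, any enol lactone formed through oxygen should be reopened by the ethoxide set free, and the aromatic diphenoxide makes the closure irreversible. The 6-methyl pattern is fixed by structure, because O1 was bonded to C8a before ring A existed.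

**Compound list**
1 | triacontanoic acid | CCCCCCCCCCCCCCCCCCCCCCCCCCCCCC(=O)O | starting material
2 | Meldrum's acid (2,2-dimethyl-1,3-dioxane-4,6-dione) | CC1(C)OC(=O)CC(=O)O1 | starting material
3 | 5-(1-hydroxytriacontylidene)-2,2-dimethyl-1,3-dioxane-4,6-dione | CCCCCCCCCCCCCCCCCCCCCCCCCCCCCC(O)=C1C(=O)OC(C)(C)OC1=O | intermediate
4 | ethyl (E)-3-(pyrrolidin-1-yl)but-2-enoate | CCOC(=O)/C=C(/N1CCCC1)C | starting material
5 | triacontanoylketene (3-oxodotriacont-1-en-1-one) | CCCCCCCCCCCCCCCCCCCCCCCCCCCCCC(=O)C=C=O | intermediate (not isolated)
6 | ethyl 3,5-dioxo-2-[1-(pyrrolidin-1-yl)ethylidene]tetratriacontanoate (push–pull alkene, geometry not fixed) | CCCCCCCCCCCCCCCCCCCCCCCCCCCCCC(=O)CC(=O)C(C(=O)OCC)=C(C)N1CCCC1 | intermediate (not isolated)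
7 | ethyl 2-methyl-6-nonacosyl-4-oxo-4H-pyran-3-carboxylate | CCCCCCCCCCCCCCCCCCCCCCCCCCCCCc1cc(=O)c(C(=O)OCC)c(C)o1 | intermediate
8 | N-methoxy-N-methylpropanamide | CCC(=O)N(C)OC | starting material
9 | lithium 3-(ethoxycarbonyl)-2-methylidene-6-nonacosyl-2H-pyran-4-olate (lithium dienolate of 7) | CCCCCCCCCCCCCCCCCCCCCCCCCCCCCC1=CC([O-])=C(C(=O)OCC)C(=C)O1.[Li+] | intermediate (not isolated)
10 | lithium 1-[3-(ethoxycarbonyl)-6-nonacosyl-4-oxo-4H-pyran-2-yl]-2-[methoxy(methyl)amino]butan-2-olate (racemic) | CCCCCCCCCCCCCCCCCCCCCCCCCCCCCc1cc(=O)c(C(=O)OCC)c(CC(CC)([O-])N(C)OC)o1.[Li+] | intermediate (not isolated)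
11 | ethyl 6-nonacosyl-4-oxo-2-(2-oxobutyl)-4H-pyran-3-carboxylate | CCCCCCCCCCCCCCCCCCCCCCCCCCCCCc1cc(=O)c(C(=O)OCC)c(CC(=O)CC)o1 | intermediate
12 | dilithium 3-(ethoxycarbonyl)-6-nonacosyl-2-(2-oxidobut-2-en-1-ylidene)-2H-pyran-4-olate (dianion of 11, geometry not fixed) | CCCCCCCCCCCCCCCCCCCCCCCCCCCCCC1=CC([O-])=C(C(=O)OCC)C(=CC([O-])=CC)O1.[Li+].[Li+] | intermediate (not isolated)
13 | 6-methyl-2-nonacosyl-4H-chromene-4,5,7(6H,8H)-trione (racemic at C6, transient) | CCCCCCCCCCCCCCCCCCCCCCCCCCCCCc1cc(=O)c2c(o1)CC(=O)C(C)C2=O | intermediate (not isolated)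
14 | 5,7-dihydroxy-6-methyl-2-nonacosyl-4H-chromen-4-one (achiral) | CCCCCCCCCCCCCCCCCCCCCCCCCCCCCc1cc(=O)c2c(O)c(C)c(O)cc2o1 | target

Total step count: 4. Longest linear sequence: 4 steps (1 → 3 → 7 → 11 → 14).

**Steps most likely to fail**

Step 4 (key step). The second deprotonation may take place at the remote CH2 of the nonacosyl chain instead of at C6. The enolate oxygen may acylate in place of carbon (enol lactonisation). The dianion may also fail to form at a temperature at which the waxy substrate stays in solution. The fallback would set out from 11 and come back at 14. The keto ester would first be closed on purpose at oxygen: catalytic TsOH in toluene with removal of ethanol should give the enol lactone 7-ethyl-2-nonacosyl-4H,5H-pyrano[4,3-b]pyran-4,5-dione F1, the isocoumarin-type lactonisation of 2-(2-oxoalkyl)benzoates. F1 would then be heated with NaOMe in MeOH–THF. Methoxide should reopen the lactone to the enolate of methyl 6-nonacosyl-4-oxo-2-(2-oxobutyl)-4H-pyran-3-carboxylate F2. Under these equilibrating conditions an O-to-C acyl migration of the benzalphthalide-to-indanedione type should drain the system into the aromatic diphenoxide, which gives 14 on acidification. No dianion is needed.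

Step 2. The enamine may be acylated at its γ-carbon through the cross-conjugated dienamine tautomer instead of at the α-carbon. Pyrrolidine set free early may intercept the acylketene as a β-keto amide, or the acylketene may dimerise. The fallback would set out from 1 and come back at 7. The acid would be converted with (COCl)2 and catalytic DMF in toluene into triacontanoyl chloride F3. Ethyl acetoacetate and N,N-dimethylacetamide dimethyl acetal should give the enaminone ethyl 2-acetyl-3-(dimethylamino)but-2-enoate F4. F4 would be deprotonated with LiN(SiMe3)2 (2.2 equiv, THF, −78 → 0 °C) and C-acylated with F3 to ethyl 2-[1-(dimethylamino)ethylidene]-3,5-dioxotetratriacontanoate F5. Aqueous HCl would then close the pyranone with loss of dimethylamine. This is the enaminone/acid chloride γ-pyrone synthesis, an anionic acylation in place of a thermal acylketene capture.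

Step 3. The stabilised dienolate may be too weak a nucleophile for the Weinreb amide. It may add in the Michael sense to a second pyranone, or the substrate may crystallise from cold THF before it is deprotonated. The fallback would set out from 7 and come back at 11. The acidic 2-methyl group would be condensed without any metal enolate with 1,1-dimethoxy-N,N-dimethylpropan-1-amine (toluene, 110 °C, removal of MeOH). This should give the enamine ethyl 2-[(E)-2-(dimethylamino)but-1-en-1-yl]-6-nonacosyl-4-oxo-4H-pyran-3-carboxylate F6, an amide acetal condensation of the kind used on 2-methyl-4-pyranones and 2-methylchromones. Mild hydrolysis (aq. AcOH, THF, rt) should then give ketone 11.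

**Further compounds**
F1 | step 4 | 7-ethyl-2-nonacosyl-4H,5H-pyrano[4,3-b]pyran-4,5-dione | CCCCCCCCCCCCCCCCCCCCCCCCCCCCCc1cc(=O)c2c(o1)C=C(CC)OC2=O
F2 | step 4 | methyl 6-nonacosyl-4-oxo-2-(2-oxobutyl)-4H-pyran-3-carboxylate | CCCCCCCCCCCCCCCCCCCCCCCCCCCCCc1cc(=O)c(C(=O)OC)c(CC(=O)CC)o1
F3 | step 2 | triacontanoyl chloride | CCCCCCCCCCCCCCCCCCCCCCCCCCCCCC(=O)Cl
F4 | step 2 | ethyl 2-acetyl-3-(dimethylamino)but-2-enoate (push–pull alkene, geometry not fixed) | CCOC(=O)C(C(C)=O)=C(C)N(C)C
F5 | step 2 | ethyl 2-[1-(dimethylamino)ethylidene]-3,5-dioxotetratriacontanoate (push–pull alkene, geometry not fixed) | CCCCCCCCCCCCCCCCCCCCCCCCCCCCCC(=O)CC(=O)C(C(=O)OCC)=C(C)N(C)C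
F6 | step 3 | ethyl 2-[(E)-2-(dimethylamino)but-1-en-1-yl]-6-nonacosyl-4-oxo-4H-pyran-3-carboxylate | CCCCCCCCCCCCCCCCCCCCCCCCCCCCCc1cc(=O)c(C(=O)OCC)c(/C=C(\CC)N(C)C)o1
A1 | direct plan | 3,5-dimethoxy-4-methylphenol | COc1cc(O)cc(OC)c1C
A2 | direct plan | 1-(6-hydroxy-2,4-dimethoxy-3-methylphenyl)ethanone | CC(=O)c1c(O)cc(OC)c(C)c1OC
A3 | direct plan | methyl triacontanoate | CCCCCCCCCCCCCCCCCCCCCCCCCCCCCC(=O)OC
A4 | direct plan | 1-(6-hydroxy-2,4-dimethoxy-3-methylphenyl)dotriacontane-1,3-dione | CCCCCCCCCCCCCCCCCCCCCCCCCCCCCC(=O)CC(=O)c1c(O)cc(OC)c(C)c1OC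
A5 | direct plan | 5,7-dimethoxy-6-methyl-2-nonacosyl-4H-chromen-4-one | CCCCCCCCCCCCCCCCCCCCCCCCCCCCCc1cc(=O)c2c(OC)c(C)c(OC)cc2o1
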